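## Retrosynthetic overview
1. The quinone comes from para-oxygenation of the O-methylated alkylresorcinol. That phenol comes from loss of CO2 from the matching alkylresorcylic acid. This is the late sequence of the polyketide pathway.
2. Ring A is the only ring made. It forms by a C2–C7 intramolecular aldol and dehydration of a 3-O-methyl-6-methyl-3,5,7-trioxo C32 acid (a tetraketide), released by hydroxide opening of a 2-pyrone (ring B, bought and sacrificed).
3. The tetraketide comes from C6–C7 Claisen acylation of lithiated 6-ethyl-4-methoxy-2-pyrone by ethyl hexacosanoate (the starter unit). The pyrone is a masked triketide that already carries the correct O-methyl group and the "methylmalonate" methyl group. Acylation, ring opening and aldol run in one flask, a formal [5+1] benzannulation in which the ester carbonyl carbon becomes an arene carbon.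
4. The 6-ethylpyrone comes from 4-methoxy-6-methyl-2-pyrone and MeI. The C26 ester comes from a C18 Grignard reagent and ethyl 8-bromooctanoate by copper-catalysed sp3–sp3 coupling.

Assumption: the target (C33H58O3) has no stereocentre and no stereogenic double bond, so it is achiral and no enantiomer has to be chosen; the side chain is read as unbranched n-pentacosyl (C25H51).

## Route

Step 1
Reactants: 1 1-bromooctadecane; 2 ethyl 8-bromooctanoate
Product: 4 ethyl hexacosanoate, via octadecylmagnesium bromide 3 (not isolated)
Conditions: Mg, THF, 50 °C; then slow addition to 2, Li2CuCl4 (3 mol %), NMP (4 equiv), THF, 0 °C → rt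
Reagents that add atoms: none
Why: Kochi–Cahiez copper-catalysed sp3–sp3 cross-coupling, in which the alkylcopper species from 3 and catalytic Li2CuCl4 displaces the primary bromide of 2 much faster than 3 adds to the ester when NMP is present and 3 is added slowly, so 18 + 8 carbons give the C26 acyl chain and no stereocentre is formed.

Step 2
Reactants: 5 4-methoxy-6-methyl-2H-pyran-2-one
Product: 7 6-ethyl-4-methoxy-2H-pyran-2-one, via lithiated methylpyrone 6 (not isolated)
Conditions: LiN(iPr)2 (1.05 equiv), THF, −78 °C; MeI (1.1 equiv), −78 → −30 °C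
Reagents that add atoms: iodomethane (MeI), CI
Why: Vinylogous enolate alkylation, in which LiN(iPr)2 deprotonates the 6-methyl group (conjugated through the diene to the lactone carbonyl) and the extended dienolate 6 is methylated at its exocyclic carbon, which installs the future ring methyl group without creating a stereocentre.

Step 3
Reactants: 7 6-ethyl-4-methoxy-2H-pyran-2-one; 4 ethyl hexacosanoate
Product: 11 4-hydroxy-2-methoxy-5-methyl-6-pentacosylbenzoic acid, via lithiated ethylpyrone 8 (not isolated), via ketopyrone 9 (not isolated), via ring-opened tetraketide acid 10 (not isolated)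
Conditions: 7 (2.2 equiv), LiN(iPr)2 (2.2 equiv), THF–DMPU, −78 °C; 4 (1 equiv, THF), −78 → 0 °C; then 2 M aq KOH (15 equiv), Ar, 45 °C, 12 h; 1 M HCl, 0 °C, pH 3
Reagents that add atoms: potassium hydroxide, [K+].[OH-]
Why: Proposed new method: a one-flask formal [5+1] benzannulation in which the extended dienolate 8 is C-acylated at its exocyclic carbon by the fatty ester (vinylogous Claisen condensation, driven by deprotonation of 9 by the second equivalent of 8), hydroxide then opens the lactone of 9 at C2 to the 3-O-methyl tetraketide 10, whose C2 (alpha to the carboxylate and gamma to the beta-methoxyenone after double-bond shift) adds to the C7 ketone, and loss of water plus enolisation at C5 aromatises the ring irreversibly and erases the labile C6 stereocentre, the closest known reaction types being the acylation of lithiated 4-methoxy-6-methyl-2-pyrone and the aqueous-alkali conversion of 6-(2-oxoalkyl)-2-pyrones into resorcylic acids (biomimetic polyketide aldol cyclisation).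

Step 4
Reactants: 11 4-hydroxy-2-methoxy-5-methyl-6-pentacosylbenzoic acid
Product: 13 5-methoxy-2-methyl-3-pentacosylcyclohexa-2,5-diene-1,4-dione (= 2-methoxy-5-methyl-6-pentacosyl-1,4-benzoquinone, target), via alkylresorcinol methyl ether 12 (not isolated)
Conditions: CF3CO2H–CHCl3 (1:2), 60 °C, 2 h; evaporate; then Co(salen) [C16H14CoN2O2] (10 mol %), O2 (1 atm), DMF–CHCl3 (1:1), 35 °C
Reagents that add atoms: dioxygen, O=O
Why: Acid-catalysed protodecarboxylation (ipso protonation para to OH and ortho to OMe of a carboxyl group twisted out of plane by two ortho substituents) gives 12, and Co(salen)-catalysed aerobic phenol oxidation (phenoxyl radical trapped by cobalt-bound dioxygen at the free para carbon, collapse of the peroxide with loss of water) gives the para-quinone, as is usual for 3-alkyl-5-methoxyphenols, with no stereocentre involved.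

## Compound list
1 | 1-bromooctadecane | CCCCCCCCCCCCCCCCCCBr | starting material
2 | ethyl 8-bromooctanoate | CCOC(=O)CCCCCCCBr | starting material
3 | octadecylmagnesium bromide | CCCCCCCCCCCCCCCCCC[Mg]Br | intermediate
4 | ethyl hexacosanoate | CCCCCCCCCCCCCCCCCCCCCCCCCC(=O)OCC | intermediate
5 | 4-methoxy-6-methyl-2H-pyran-2-one | CC1=CC(OC)=CC(=O)O1 | starting material
6 | 6-(lithiomethyl)-4-methoxy-2H-pyran-2-one (extended lithium dienolate) | [Li]CC1=CC(OC)=CC(=O)O1 | intermediate
7 | 6-ethyl-4-methoxy-2H-pyran-2-one | CCC1=CC(OC)=CC(=O)O1 | intermediate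
8 | 6-(1-lithioethyl)-4-methoxy-2H-pyran-2-one (extended lithium dienolate) | [Li]C(C)C1=CC(OC)=CC(=O)O1 | intermediate
9 | 4-methoxy-6-(3-oxooctacosan-2-yl)-2H-pyran-2-one (racemic, labile centre) | CCCCCCCCCCCCCCCCCCCCCCCCCC(=O)C(C)C1=CC(OC)=CC(=O)O1 | intermediate
10 | (2E)-3-methoxy-6-methyl-5,7-dioxodotriacont-2-enoic acid (racemic, present as potassium salts, tautomers equilibrate) | CCCCCCCCCCCCCCCCCCCCCCCCCC(=O)C(C)C(=O)C/C(OC)=C\C(=O)O | intermediate
11 | 4-hydroxy-2-methoxy-5-methyl-6-pentacosylbenzoic acid | CCCCCCCCCCCCCCCCCCCCCCCCCC1=C(C)C(O)=CC(OC)=C1C(=O)O | intermediate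
12 | 5-methoxy-2-methyl-3-pentacosylphenol | CCCCCCCCCCCCCCCCCCCCCCCCCC1=C(C)C(O)=CC(OC)=C1 | intermediate
13 | 5-methoxy-2-methyl-3-pentacosylcyclohexa-2,5-diene-1,4-dione (achiral) | CCCCCCCCCCCCCCCCCCCCCCCCCC1=C(C)C(=O)C=C(OC)C1=O | target

## Step count and risks
Total step count: 4.
Longest linear sequence: 3 steps (1 → 3 → 4 or 2 → 3 → 4).

**Most likely to fail: step 3.**
- The secondary, delocalised carbanion 8 may acylate slowly with the poorly soluble C26 ester.
- Hydroxide may cleave the 2-methyl-1,3-dicarbonyl unit irreversibly (retro-Claisen).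
- Hydroxide may hydrolyse the enol ether before the aldol closes.

The fallback sets out from 4, uses 8, passes through 9 as an isolated compound and comes back to the route at 12. Reduce 4 with iBu2AlH (toluene, −78 °C) to hexacosanal F1. Add 8 to it, a carbonyl addition instead of a Claisen acylation that needs only one equivalent of 8. This gives 6-(3-hydroxyoctacosan-2-yl)-4-methoxy-2H-pyran-2-one F2 as a diastereomer mixture. Oxidise F2 with Dess–Martin periodinane to 9 and purify it. Close ring A with NaOMe in MeOH–THF, where alkoxide cleavage of the dicarbonyl unit is reversible, C2–H is more acidic (alpha to an ester) and only aromatisation is irreversible. This gives methyl 4-hydroxy-2-methoxy-5-methyl-6-pentacosylbenzoate F3. Saponify and decarboxylate F3 with KOH in ethylene glycol–water at 150 °C followed by hot acidification, which gives 12.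

**Second: step 4.**
- Decarboxylation may be incomplete.
- The aerobic stage may give C–C coupled dimers at the free ortho position.

The fallback sets out from 11 and comes back at 13 without a separate decarboxylation. Treat 11 with (KO3S)2NO (2.5 equiv) and Bu4NHSO4 in phosphate buffer and CH2Cl2–H2O (Teuber oxidation with ipso displacement). The phenoxyl radical is trapped at the carboxyl-bearing para carbon to give dipotassium N-[(1-carboxy-2-methoxy-5-methyl-4-oxo-6-pentacosylcyclohexa-2,5-dien-1-yl)oxy]imidodisulfonate F4. F4 fragments with loss of CO2 and N–O cleavage to 13. Any 12 formed by adventitious decarboxylation is oxidised by the same reagent to 13.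

**Third: step 2.**
- C3-methylation and double methylation compete with the wanted monoalkylation.
- The product 7 leads to the hindered secondary carbanion that weakens step 3.

The fallback sets out from 5 (as its anion 6) and 4 and comes back at 9. It reverses the order of the two C–C bond formations. Acylate the primary anion 6 (2.2 equiv) with 4 and quench with NH4Cl to isolate 4-methoxy-6-(2-oxoheptacosyl)-2H-pyran-2-one F5. Then C-methylate its active methylene with MeI and K2CO3 in acetone–THF to give 9, which enters the KOH stage of step 3.

## Further compounds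
F1 | step 3 | hexacosanal | CCCCCCCCCCCCCCCCCCCCCCCCCC=O
F2 | step 3 | 6-(3-hydroxyoctacosan-2-yl)-4-methoxy-2H-pyran-2-one (racemic diastereomer mixture) | CCCCCCCCCCCCCCCCCCCCCCCCCC(O)C(C)C1=CC(OC)=CC(=O)O1
F3 | step 3 | methyl 4-hydroxy-2-methoxy-5-methyl-6-pentacosylbenzoate | CCCCCCCCCCCCCCCCCCCCCCCCCC1=C(C)C(O)=CC(OC)=C1C(=O)OC
F4 | step 4 | dipotassium N-[(1-carboxy-2-methoxy-5-methyl-4-oxo-6-pentacosylcyclohexa-2,5-dien-1-yl)oxy]imidodisulfonate (racemic) | CCCCCCCCCCCCCCCCCCCCCCCCCC1=C(C)C(=O)C=C(OC)C1(C(=O)O)ON(S(=O)(=O)[O-])S(=O)(=O)[O-].[K+].[K+]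
F5 | step 2 | 4-methoxy-6-(2-oxoheptacosyl)-2H-pyran-2-one | CCCCCCCCCCCCCCCCCCCCCCCCCC(=O)CC1=CC(OC)=CC(=O)O1
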